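**Strategy**

The route disconnects ring C of the upper (guibourtinidol) unit across O1–C8a and C3–C4. Ring A offers a 1,3-dielectrophile: C4, the doubly benzylic carbon, is held as the carbonyl of diaryl ketone 6 (the lower fisetinidol unit already on it through C8′), and C8a as the ortho C–F carbon. In one pot the β-oxido alkyllithium from (R)-bromohydrin 8 (O1–C2–C3, C2 preset) adds to C4 and its alkoxide then displaces fluoride at C8a, closing ring C. Dehydration and hydroboration anti to the C2 aryl group then set C3 and C4, and hydrogenolysis releases the target.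

Key step: step 4

Assumption: (−)-fisetinidol, the (2R,3S) flavan-3-ol of the lower unit, is bought as the isolated natural product. Flavan numbering is used throughout; atoms of the lower unit carry a prime; rings A, C, B belong to the upper unit and rings D, F, E to the lower unit.

**Route**

Step 1
Reactants: 1 (−)-fisetinidol
Product: 2 tetra-O-benzylfisetinidol (2R,3S; all four hydroxyl groups benzylated)
Conditions: BnBr, K2CO3, DMF, rt; then NaH, Bu4NI, 0 °C → rt
Reagents that add atoms: benzyl bromide, BrCc1ccccc1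
Why: Williamson etherification should cap the three phenols under the mild carbonate base first (so that no free phenoxide meets strong base, which could open ring F through a quinone methide and epimerise C2′) and the C3′ alkoxide afterwards, and no stereocentre is touched.

Step 2
Reactants: 2 tetra-O-benzylfisetinidol; 3 4-(benzyloxy)-2-fluorobenzonitrile
Product: 6 diaryl ketone [4-(benzyloxy)-2-fluorophenyl](tetra-O-benzylfisetinidol-8′-yl)methanone, via 8′-lithio arene 4 (not isolated), via N-lithio ketimine 5 (not isolated)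
Conditions: n-BuLi, TMEDA, THF, −20 → 0 °C; then 3, −78 °C → rt; then 2 M HCl, THF, 50 °C
Reagents that add atoms: water, O
Why: Directed ortho-metalation should take place at C8′ of ring D, the only aryl C–H flanked by two oxygen substituents (O1′ and the 7′-benzyloxy group) and not the C6′ site of electrophilic substitution, after which the aryllithium adds once to the nitrile and the ketimine is hydrolysed to the ketone, with no stereocentre involved.

Step 3
Reactants: 7 2-bromo-1-[4-(benzyloxy)phenyl]ethan-1-one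
Product: 8 (R)-2-bromo-1-[4-(benzyloxy)phenyl]ethan-1-ol
Conditions: (R)-2-methyl-CBS-oxazaborolidine (cat.), BH3·SMe2, THF, −20 °C; MeOH
Reagents that add atoms: none
Why: Corey–Bakshi–Shibata reduction, in which borane bound to the (R)-oxazaborolidine should deliver hydride to the ketone face that places the aryl group in the large-group position, is expected to set the carbinol carbon as R, which becomes C2 of ring C.

Step 4
Reactants: 8 (R)-2-bromo-1-[4-(benzyloxy)phenyl]ethan-1-ol; 6 diaryl ketone
Product: 11 4-aryl-flavan-4-ol (2S; both C4 epimers; aryl = tetra-O-benzylfisetinidol-8′-yl), via β-oxido alkyllithium 9 (not isolated), via dilithium 1,3-diolate 10 (not isolated)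
Conditions: 8: n-BuLi (1 equiv), THF, −78 °C, then lithium 4,4′-di-tert-butylbiphenylide (2 equiv), −78 °C; then 6, −78 → −30 °C; then KOtBu, DMF, 70 °C; then H2O
Reagents that add atoms: none
Why: Deprotonation of 8 and two-electron reduction of its C–Br bond should give the β-oxido alkyllithium 9, which adds through C3 to the ketone carbon C4 of 6 (1,2-carbonyl addition) to make C3–C4; after the switch to the potassium alkoxide and heating, O1 on C2 attacks C8a and expels fluoride through a Meisenheimer adduct (intramolecular SNAr etherification) to make O1–C8a. The closest known reaction types are the addition of halohydrin-derived β-oxido organolithiums to ketones to give 1,3-diols and the base-mediated closure of 3-(2-fluoroaryl)propan-1-olates to chromans. Ring C closes in the 6-exo-trig mode at the aromatic C8a carbon (exo to the C8a=C8 bond of ring A). C2 is carried through unchanged because only its O–H bond and the remote C–Br bond react; the new carbinol centre C4 forms without control and is erased in step 5. The step needs carbon-before-oxygen reactivity, which the temperature profile secures (the carbanion adds at −78 °C, the alkoxide reaches C–F only on heating), and it needs 9 to survive β-elimination of Li2O, for which it is kept at −78 °C until consumed. Closure by the right oxygen is secured by the substrate, since the C4 alkoxide could reach C8a only through a four-membered ring.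

Step 5
Reactants: 11 4-aryl-flavan-4-ol
Product: 12 (2S)-4-aryl-2H-chromene (4-aryl-flav-3-ene; aryl = tetra-O-benzylfisetinidol-8′-yl)
Conditions: MsCl, Et3N, CH2Cl2, 0 °C → rt
Reagents that add atoms: none
Why: Mesylation of the tertiary, doubly benzylic carbinol and E1-type loss of the sulfonate (a dehydration) can take a proton only from C3, so both C4 epimers should converge on the C3=C4 alkene, while the amine buffer keeps the acid-labile aryl allyl ether at C2 from ionising and C2 intact.

Step 6
Reactants: 12 (2S)-4-aryl-2H-chromene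
Product: 13 hexa-O-benzyl guibourtinidol-(4α→8)-fisetinidol (2R,3S,4S in the upper unit; free 3-OH)
Conditions: BH3·THF, THF, 0 °C → rt; then NaOH, H2O2, H2O, 0 °C → rt
Reagents that add atoms: hydrogen peroxide, OO
Why: Hydroboration–oxidation adds H and B syn across C3=C4, with boron on the less substituted C3 and on the face anti to the pseudo-axial C2 aryl group, and the oxidation proceeds with retention, so the 3-OH should come out trans to the 2-aryl group and the C4 hydrogen cis to the 3-OH, which sets C3 (S) and C4 (S) with the 4-aryl group trans to 3-OH and cis to the 2-aryl group.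

Step 7
Reactants: 13 hexa-O-benzyl guibourtinidol-(4α→8)-fisetinidol
Product: 14 guibourtinidol-(4α→8)-fisetinidol (target, CNP0176366.1)
Conditions: H2 (1 atm), Pd(OH)2/C, THF–MeOH, rt
Reagents that add atoms: none
Why: Hydrogenolysis of the six benzyl ethers over Pd(OH)2/C at 1 atm should leave the cyclic benzylic C2–O1 and C2′–O1′ ethers and the C4–C8′ bond in place, since these cleave far more slowly than O-benzyl groups, and it touches no stereocentre.

**Compound list**

1 | (−)-fisetinidol, (2R,3S)-2-(3,4-dihydroxyphenyl)-3,4-dihydro-2H-chromene-3,7-diol | Oc1ccc2c(c1)O[C@H](c1ccc(O)c(O)c1)[C@@H](O)C2 | starting material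
2 | tetra-O-benzylfisetinidol, (2R,3S)-3,7-bis(benzyloxy)-2-[3,4-bis(benzyloxy)phenyl]-3,4-dihydro-2H-chromene | c1ccccc1COc1ccc2c(c1)O[C@H](c1ccc(OCc3ccccc3)c(OCc3ccccc3)c1)[C@@H](OCc1ccccc1)C2 | intermediate
3 | 4-(benzyloxy)-2-fluorobenzonitrile | N#Cc1ccc(OCc2ccccc2)cc1F | starting material
4 | 8′-lithio arene, [(2R,3S)-3,7-bis(benzyloxy)-2-[3,4-bis(benzyloxy)phenyl]-3,4-dihydro-2H-chromen-8-yl]lithium | [Li]c1c(OCc2ccccc2)ccc2c1O[C@H](c1ccc(OCc3ccccc3)c(OCc3ccccc3)c1)[C@@H](OCc1ccccc1)C2 | intermediate
5 | N-lithio ketimine of ketone 6 | [Li]N=C(c1ccc(OCc2ccccc2)cc1F)c1c(OCc2ccccc2)ccc2c1O[C@H](c1ccc(OCc3ccccc3)c(OCc3ccccc3)c1)[C@@H](OCc1ccccc1)C2 | intermediate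
6 | diaryl ketone, [4-(benzyloxy)-2-fluorophenyl][(2R,3S)-3,7-bis(benzyloxy)-2-[3,4-bis(benzyloxy)phenyl]-3,4-dihydro-2H-chromen-8-yl]methanone | O=C(c1ccc(OCc2ccccc2)cc1F)c1c(OCc2ccccc2)ccc2c1O[C@H](c1ccc(OCc3ccccc3)c(OCc3ccccc3)c1)[C@@H](OCc1ccccc1)C2 | intermediate
7 | 2-bromo-1-[4-(benzyloxy)phenyl]ethan-1-one | O=C(CBr)c1ccc(OCc2ccccc2)cc1 | starting material
8 | (R)-2-bromo-1-[4-(benzyloxy)phenyl]ethan-1-ol | O[C@@H](CBr)c1ccc(OCc2ccccc2)cc1 | intermediate
9 | β-oxido alkyllithium, lithium (1S)-1-[4-(benzyloxy)phenyl]-2-lithioethan-1-olate (same spatial arrangement as 8) | [Li]C[C@H](O[Li])c1ccc(OCc2ccccc2)cc1 | intermediate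
10 | dilithium 1,3-diolate from addition of 9 to 6 (3S at the benzylic carbinol; tertiary carbinol either configuration) | [Li]OC(C[C@H](O[Li])c1ccc(OCc2ccccc2)cc1)(c1ccc(OCc2ccccc2)cc1F)c1c(OCc2ccccc2)ccc2c1O[C@H](c1ccc(OCc3ccccc3)c(OCc3ccccc3)c1)[C@@H](OCc1ccccc1)C2 | intermediate
11 | (2S,4RS)-7-(benzyloxy)-2-[4-(benzyloxy)phenyl]-4-[(2R,3S)-3,7-bis(benzyloxy)-2-[3,4-bis(benzyloxy)phenyl]-3,4-dihydro-2H-chromen-8-yl]-3,4-dihydro-2H-chromen-4-ol | c1ccccc1COc1ccc(cc1)[C@H]1Oc2cc(OCc3ccccc3)ccc2C(O)(c2c(OCc3ccccc3)ccc3c2O[C@H](c2ccc(OCc4ccccc4)c(OCc4ccccc4)c2)[C@@H](OCc2ccccc2)C3)C1 | intermediate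
12 | (2S)-7-(benzyloxy)-2-[4-(benzyloxy)phenyl]-4-[(2R,3S)-3,7-bis(benzyloxy)-2-[3,4-bis(benzyloxy)phenyl]-3,4-dihydro-2H-chromen-8-yl]-2H-chromene | c1ccccc1COc1ccc(cc1)[C@H]1Oc2cc(OCc3ccccc3)ccc2C(c2c(OCc3ccccc3)ccc3c2O[C@H](c2ccc(OCc4ccccc4)c(OCc4ccccc4)c2)[C@@H](OCc2ccccc2)C3)=C1 | intermediate
13 | (2R,3S,4S)-7-(benzyloxy)-2-[4-(benzyloxy)phenyl]-4-[(2R,3S)-3,7-bis(benzyloxy)-2-[3,4-bis(benzyloxy)phenyl]-3,4-dihydro-2H-chromen-8-yl]-3,4-dihydro-2H-chromen-3-ol | c1ccccc1COc1ccc(cc1)[C@H]1Oc2cc(OCc3ccccc3)ccc2[C@@H](c2c(OCc3ccccc3)ccc3c2O[C@H](c2ccc(OCc4ccccc4)c(OCc4ccccc4)c2)[C@@H](OCc2ccccc2)C3)[C@@H]1O | intermediate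
14 | guibourtinidol-(4α→8)-fisetinidol, (2R,3S,4S)-4-[(2R,3S)-2-(3,4-dihydroxyphenyl)-3,7-dihydroxy-3,4-dihydro-2H-chromen-8-yl]-2-(4-hydroxyphenyl)-3,4-dihydro-2H-chromene-3,7-diol | Oc1ccc([C@H]2Oc3cc(O)ccc3[C@@H](c3c(O)ccc4c3O[C@H](c3ccc(O)c(O)c3)[C@@H](O)C4)[C@@H]2O)cc1 | target

**Count and risks**

Total steps: 7. Longest linear sequence: 6 (steps 1, 2, 4, 5, 6, 7); step 3 supplies the side branch.

Step 4. What may go wrong: the β-oxido alkyllithium may be lost by β-elimination of Li2O before it adds; the benzyl ether of 8 may be cleaved by electron transfer from the arene radical anion; addition to the hindered carbonyl may be slow; displacement of the unactivated fluoride may lag behind decomposition. Fallback, from 8 and 6 back to 12: 8 is treated with PhSO2Na (DMF, 60 °C) to give (R)-1-[4-(benzyloxy)phenyl]-2-(phenylsulfonyl)ethan-1-ol F1. Its dianion (2 equiv n-BuLi, THF, −78 °C) carries a sulfonyl-stabilised carbanion that needs no reductive lithiation and cannot lose oxide. It is added to 6, the diolate is closed by the same KOtBu/DMF heating, and the tertiary alkoxide is capped with Ac2O to give the 4-acetoxy-4-aryl-3-(phenylsulfonyl)flavan F2. Julia–Lythgoe reductive elimination with sodium amalgam, Na(Hg), and Na2HPO4 in MeOH–THF then gives 12.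

Step 2. What may go wrong: lithiation may compete at the benzylic CH2 groups of the benzyl ethers (followed by Wittig rearrangement); the aryllithium may take the acidic ring proton between F and OBn of 3 or displace its fluoride instead of adding to the nitrile; the hindered ketimine may resist hydrolysis. Fallback, from 2 back to 6: the lithio species from 2 is quenched at −78 °C with 4-(benzyloxy)-2-fluorobenzaldehyde (O=Cc1ccc(OCc2ccccc2)cc1F), whose carbonyl addition outruns proton transfer and fluoride displacement, to give the benzhydrol [4-(benzyloxy)-2-fluorophenyl](tetra-O-benzylfisetinidol-8′-yl)methanol F3 (either carbinol configuration). Dess–Martin oxidation (CH2Cl2, rt) then gives 6 without any ketimine hydrolysis.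

Step 6. What may go wrong: borane may add slowly to the hindered trisubstituted alkene flanked by ring D, and facial discrimination by the C2 aryl group may be incomplete. Fallback, from 12 back to 13: acridinium photoredox anti-Markovnikov hydroacetoxylation (9-mesityl-10-methylacridinium tetrafluoroborate, AcOH, PhSH as hydrogen-atom donor, blue light, CH2Cl2). Acetate should add to C3 of the alkene radical cation anti to the C2 aryl group, and hydrogen-atom transfer to the C4 diarylmethyl radical should place ring D pseudo-equatorial, to give the 3-O-acetate of 13 F4. Methanolysis (K2CO3, MeOH, rt) then gives 13.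

Further compounds
F1 | step 4 | (R)-1-[4-(benzyloxy)phenyl]-2-(phenylsulfonyl)ethan-1-ol | O[C@@H](CS(=O)(=O)c1ccccc1)c1ccc(OCc2ccccc2)cc1
F2 | step 4 | (2R)-4-acetoxy-7-(benzyloxy)-2-[4-(benzyloxy)phenyl]-3-(phenylsulfonyl)-4-(tetra-O-benzylfisetinidol-8′-yl)-3,4-dihydro-2H-chromene (C3 and C4 either configuration) | c1ccccc1COc1ccc(cc1)[C@H]1Oc2cc(OCc3ccccc3)ccc2C(OC(C)=O)(c2c(OCc3ccccc3)ccc3c2O[C@H](c2ccc(OCc4ccccc4)c(OCc4ccccc4)c2)[C@@H](OCc2ccccc2)C3)C1S(=O)(=O)c1ccccc1
F3 | step 2 | [4-(benzyloxy)-2-fluorophenyl][(2R,3S)-3,7-bis(benzyloxy)-2-[3,4-bis(benzyloxy)phenyl]-3,4-dihydro-2H-chromen-8-yl]methanol (either carbinol configuration) | OC(c1ccc(OCc2ccccc2)cc1F)c1c(OCc2ccccc2)ccc2c1O[C@H](c1ccc(OCc3ccccc3)c(OCc3ccccc3)c1)[C@@H](OCc1ccccc1)C2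
F4 | step 6 | (2R,3S,4S)-7-(benzyloxy)-2-[4-(benzyloxy)phenyl]-4-(tetra-O-benzylfisetinidol-8′-yl)-3,4-dihydro-2H-chromen-3-yl acetate | c1ccccc1COc1ccc(cc1)[C@H]1Oc2cc(OCc3ccccc3)ccc2[C@@H](c2c(OCc3ccccc3)ccc3c2O[C@H](c2ccc(OCc4ccccc4)c(OCc4ccccc4)c2)[C@@H](OCc2ccccc2)C3)[C@@H]1OC(C)=O
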